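## Structural features

The target is one cyclohexane ring, numbered throughout as C1 (methyl and vinyl), C2 (CH2), C3 (ester oxygen), C4 (1-carboxyvinyl), C5 (hydroxyl) and C6 (3-hydroxyprop-1-en-2-yl). It has five stereocentres: C3 to C6 are contiguous and the quaternary C1 sits next to C6. The vinyl group, the C6 alkenyl arm, the C5 hydroxyl and the C4 acrylic arm lie on one face; the C3 acyloxy group and the C1 methyl lie on the other. The C4 arm and the C5 hydroxyl form a γ-hydroxy acrylic acid, which is a conjugate acceptor and can close to a cis-fused α-methylene lactone under acid. The side chain is a Z-configured 4-acetoxy-2-methylbut-2-enoate that can isomerise or cyclise to a butenolide, and its acetate must survive next to a free primary allylic alcohol. The real difficulty is C1: methyl and vinyl are nearly the same size, so a reagent attacking C6 after C1 is built is not steered, and the C1/C6/C5 relationship has to be fixed by ring geometry. The key step uses the C5 oxygen beside the C3=C4 double bond of a cyclohexenol: a carbon radical tethered to O5 through an acetal can reach only C4, on the face of O5, closing an oxolane fused at C4–C5 and leaving a C3 radical open to oxygen on the far face.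

## Logic of the disconnections

29 to 28. No C–C bond is cut; the carboxyl carbon is taken back to a lactol carbon bonded to O5. This hides the acid and the C5 hydroxyl in one ring until the last step. The forward oxidation must work on the small open-chain enal fraction and the product must not meet strong acid.

28 to 27. The exocyclic C=CH2 bond on the C4 arm is cut, the methylene coming from formaldehyde. This leaves a saturated lactol. The forward step needs the lactol to open to an enolisable aldehyde without the amine adding to the unsaturated esters.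

27 to 26. The lactol O–H and the primary O–H are returned to an ethyl acetal and a silyl ether. Both fall in one acid treatment, so no deprotection is needed after the acid exists. The esters must survive that treatment.

26 to 22 and 24, then 22 to 19 and 21. The side-chain C=C bond is cut, then the ester C–O bond at C3. Building the Z olefin on the substrate avoids handling a free Z-configured γ-acetoxy acid and puts the acetate in directly. The olefination must be Z-selective, and C3–OH must be the only free hydroxyl in 19.

19 to 17. The C4–CH2 bond and the C3–O bond are cut. This removes two stereocentres and one ring and returns to a cyclohexenol carrying only C1, C5 and C6. The forward step must close 5-exo onto C4 and take up oxygen at C3 anti to the new ring.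

17 to 15 and 16, then 15 to 14. The acetal C–O and C–Br bonds are cut, then the Si–O bond. This leaves a diol whose primary hydroxyl is silylated first, so that the hindered C5 hydroxyl is the only one left for acetal formation.

14 to 13 to 12. The vinyl C=C bond is cut back to a lactol carbon bonded to O5, and the arm alcohol is raised to an acrylate. The vinyl group and the C5 hydroxyl thus come from one bridged lactone, which fixes them cis. The hydride must stop at the lactol, and the ylide must open it.

12 to 8. The arm C=CH2 bond is cut, leaving a plain acetate arm. The only enolisable position in 8 is that arm.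

8 to 7 to 6. The C5–O bond is cut and the double bond is returned from C3=C4 to C4=C5. The C1 carboxyl can deliver oxygen to C5 only on its own face, and the elimination then places the alkene where the key step needs it. The lactonisation must form the five-membered ring, and the elimination must be anti.

6 to 5 to 3 and 4. The C1–C6 and C2–C3 bonds are cut in a cycloaddition. C1 and C6 are set together, so nothing has to react at C6 beside an existing methyl/vinyl centre. A conjugate-addition route to C1 followed by alkenylation at C6 was set aside for two reasons: a methyl nucleophile is prone to add at the far end of a vinyl-extended acceptor, and methyl versus vinyl gives no facial bias at C6. The forward step must be ortho-, endo- and face-selective.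

3 to 1, 21 to 20, 24 to 23. A double-bond shift, an ester cleavage and an alkene cleavage connect these to commercial materials.

## Other disconnections considered

Alternative 1: The cut is at C1–CH and C6–C(alkenyl), reading the two alkenyl groups as halves of one cyclobutene. The forward key step is irradiation of enone A1 with alkyne A2, which should give the cis-fused cyclobutene A3 by [2+2] photocycloaddition. Ring-opening metathesis with ethene (second-generation Grubbs catalyst) and reduction of the C5 ketone would follow. In its favour, the four-membered ring can only be cis-fused, so the vinyl/C6-arm relationship is certain; on this point it is better than the endo preference relied on in the chosen plan. C3 and C4 are already in A1, so no tin and no oxygen trapping are needed. Against it, a terminal alkyne is expected to give both head-to-head and head-to-tail adducts, the face of addition must be controlled by the C3/C4 substituents of A1, and the cyclobutenyl ketone can react further under light. A1 itself needs an enantioselective synthesis with a trans C3/C4 pair, and the C5 ketone must later be reduced to the axial alcohol. Mechanistically it is a triplet biradical process with little handle on regiochemistry, where the chosen plan uses a concerted cycloaddition and a tethered radical closure. In step count the two are probably equal, because the steps saved at C3/C4 are spent on making A1.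

Alternative 2: The cut is at C1–C2. Anodic oxidation of enol ether A4 would give a radical cation that is trapped by the allylsilane, forming the quaternary centre and the vinyl group and leaving C3 as the dimethyl ketal A5. In its favour, the quaternary centre is made under neutral, reagent-free conditions and C3 arrives oxygenated; on reagent economy it is better than the chosen plan. Against it, A5 holds only C1 and C5, and their relation rests on a chair transition state that must tell methyl from the forming vinyl. C4 can be reached from the C3 ketone, but C6 lies between C1 and C5 and is not activated by anything in A5. Structurally this leaves the hardest part (C6 and its relation to C1) unsolved, and the step count would be clearly higher than in the chosen plan.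

Alternative 3: The cut is at C4–C5. Divalent chromium (CrCl2) would convert the allylic bromide of A6 into an allylchromium species that adds through its γ-carbon to the aldehyde, closing the ring and forming the acrylate of A7 in one step. In its favour, the acrylate is delivered directly, so the end game needs no methylenation and no oxidation; on end-game step economy it is better than the chosen plan. Against it, A6 must carry C1, C3 and C6 on an open chain, which moves the methyl/vinyl problem to an acyclic setting. The aldehyde is α-branched and β,γ-unsaturated, so it can epimerise or conjugate. The closure must give the C4/C5 cis product, while chromium allylations usually favour the anti arrangement. Chromium is used in excess. Overall the ring closure is elegant but the precursor is harder to make than 17.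

Key step: step 11

Assumption 1: the (S)-oxazaborolidinium catalyst of step 2 is taken to give 5 in the configuration drawn; its mirror-image catalyst is used if the sense is the opposite.
Assumption 2: the acetal and lactol carbons of 13, 17–19, 22 and 25–28 and the arm α-carbon of 10 and 11 form as epimer mixtures; the SMILES leave them undefined and none survives in 29.

## Route

Step 1
Reactants: 1 methyl (2E,4E)-hexa-2,4-dienoate (methyl sorbate)
Product: 3 methyl (3E)-hexa-3,5-dienoate, via lithium trienolate 2 (not isolated)
Conditions: LiN(i-Pr)2, DMPU, THF, −78 °C; then AcOH, −78 °C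
Reagents that add atoms: none
Why: Deconjugative protonation: deprotonation at the terminal methyl gives the extended enolate, and kinetic protonation at the α-carbon moves the diene to C3–C6. No stereocentre is formed; any Z isomer does not react in step 2.

Step 2
Reactants: 3 methyl (3E)-hexa-3,5-dienoate; 4 2-methylprop-2-enal (methacrolein)
Product: 5 methyl 2-[(1R,6S)-6-formyl-6-methylcyclohex-2-en-1-yl]acetate
Conditions: (S)-3,3-diphenyl-1-(2-methylphenyl)tetrahydro-1H,3H-pyrrolo[1,2-c][1,3,2]oxazaborole·Tf2NH (10 mol%), CH2Cl2, −78 → −40 °C
Reagents that add atoms: none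
Why: Lewis-acid-catalysed Diels–Alder reaction; the 1-substituted diene bonds its substituted terminus to the formyl-bearing carbon (ortho), which forms C1–C6 and C2–C3. The endo transition state puts the formyl group cis to the ester arm, and the chiral boron cation blocks one face of the bound enal, which sets C1 and C6 absolutely.

Step 3
Reactants: 5 methyl 2-[(1R,6S)-6-formyl-6-methylcyclohex-2-en-1-yl]acetate
Product: 6 (1S,2R)-2-(2-methoxy-2-oxoethyl)-1-methylcyclohex-3-ene-1-carboxylic acid
Conditions: NaClO2, NaH2PO4, 2-methyl-2-butene, t-BuOH/H2O, 0 °C → rt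
Reagents that add atoms: sodium chlorite, [Na+].[O-]Cl=O
Why: Pinnick oxidation of an aldehyde on a quaternary carbon, so nothing can epimerise; the alkene scavenger protects the ring double bond from HOCl.

Step 4
Reactants: 6 (1S,2R)-2-(2-methoxy-2-oxoethyl)-1-methylcyclohex-3-ene-1-carboxylic acid
Product: 7 methyl 2-(4-iodo-1-methyl-7-oxo-6-oxabicyclo[3.2.1]octan-8-yl)acetate
Conditions: I2, NaHCO3, MeCN/H2O, 0 °C, dark
Reagents that add atoms: iodine, II
Why: Iodolactonisation; the carboxylate closes the five-membered lactone onto C5, which it can reach only on its own face, so the C5 oxygen is cis to the C1 carbonyl. Anti addition places iodine on C4 trans to that oxygen.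

Step 5
Reactants: 7 methyl 2-(4-iodo-1-methyl-7-oxo-6-oxabicyclo[3.2.1]octan-8-yl)acetate
Product: 8 methyl 2-(1-methyl-7-oxo-6-oxabicyclo[3.2.1]oct-3-en-8-yl)acetate
Conditions: DBU, toluene, 80 °C
Reagents that add atoms: none
Why: E2 dehydroiodination; the axial iodide has an anti-periplanar hydrogen only on C3, and loss toward C5 would need a bridgehead double bond. The alkene therefore ends at C3=C4 beside the C5 oxygen.

Step 6
Reactants: 8 methyl 2-(1-methyl-7-oxo-6-oxabicyclo[3.2.1]oct-3-en-8-yl)acetate
Product: 12 methyl 2-(1-methyl-7-oxo-6-oxabicyclo[3.2.1]oct-3-en-8-yl)prop-2-enoate, via lithium ester enolate 9 (not isolated), via Mannich base 10 (not isolated), via trimethylammonium iodide 11 (not isolated)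
Conditions: LiN(i-Pr)2, THF, −78 °C; Me2N=CH2+ I−, −78 → 0 °C; then MeI, rt; then DBU, rt
Reagents that add atoms: dimethylmethyleneammonium iodide, C=[N+](C)C.[I-]
Why: Mannich reaction of the ester enolate, N-methylation and Hofmann-type elimination give the α-methylene ester. The lactone α-carbon is quaternary, so the arm is the only enolisable site, and no stereocentre remains on the arm.

Step 7
Reactants: 12 methyl 2-(1-methyl-7-oxo-6-oxabicyclo[3.2.1]oct-3-en-8-yl)prop-2-enoate
Product: 13 8-(3-hydroxyprop-1-en-2-yl)-1-methyl-6-oxabicyclo[3.2.1]oct-3-en-7-ol (bridged lactol)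
Conditions: i-Bu2AlH (3.5 equiv), CH2Cl2, −78 °C; aqueous potassium sodium tartrate
Reagents that add atoms: none
Why: Aluminium hydride reduction; the acrylate is reduced 1,2 to the allylic alcohol, and the lactone stops at the lactol because its aluminium hemiacetal is stable at −78 °C.

Step 8
Reactants: 13 8-(3-hydroxyprop-1-en-2-yl)-1-methyl-6-oxabicyclo[3.2.1]oct-3-en-7-ol
Product: 14 (1R,5R,6R)-5-ethenyl-6-(3-hydroxyprop-1-en-2-yl)-5-methylcyclohex-2-en-1-ol
Conditions: Ph3PCH3Br, n-BuLi, THF, 0 °C; then 13, 0 °C → rt
Reagents that add atoms: methyltriphenylphosphonium bromide, C[P+](c1ccccc1)(c1ccccc1)c1ccccc1.[Br-]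
Why: Wittig methylenation of the lactol through its hydroxy-aldehyde form; the aldehyde sits on quaternary C1 and cannot epimerise. The vinyl group and the freed C5 hydroxyl come from the same bridge and are therefore cis.

Step 9
Reactants: 14 (1R,5R,6R)-5-ethenyl-6-(3-hydroxyprop-1-en-2-yl)-5-methylcyclohex-2-en-1-ol
Product: 15 (1R,5R,6R)-6-[3-(tert-butyldimethylsilyloxy)prop-1-en-2-yl]-5-ethenyl-5-methylcyclohex-2-en-1-ol
Conditions: TBSCl (1.05 equiv), imidazole, CH2Cl2, −20 → 0 °C
Reagents that add atoms: tert-butyldimethylsilyl chloride, CC(C)(C)[Si](C)(C)Cl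
Why: Silylation selective for the primary allylic hydroxyl over the axial secondary hydroxyl flanked by C6 and the 1,3-related vinyl group.

Step 10
Reactants: 15 (1R,5R,6R)-6-[3-(tert-butyldimethylsilyloxy)prop-1-en-2-yl]-5-ethenyl-5-methylcyclohex-2-en-1-ol; 16 ethyl vinyl ether
Product: 17 2-bromo-1-ethoxyethyl acetal of 15 at the C5 oxygen (cyclohexenyl bromoacetal)
Conditions: NBS, CH2Cl2, −40 → 0 °C
Reagents that add atoms: N-bromosuccinimide, O=C1CCC(=O)N1Br
Why: Haloacetalisation; the electron-rich enol ether takes up Br+ far faster than the other alkenes, and the only free hydroxyl captures the oxocarbenium ion.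

Step 11
Reactants: 17 cyclohexenyl bromoacetal
Product: 19 2-ethoxy-6-ethenyl-6-methyl-7-[3-(tert-butyldimethylsilyloxy)prop-1-en-2-yl]octahydro-1-benzofuran-4-ol (cis-fused lactol ethyl acetal; free C3 hydroxyl), via C3 hydroperoxide 18 (not isolated)
Conditions: Bu3SnH (syringe pump), Et3B (cat.), dry air, toluene, 0 °C; then PPh3, rt
Reagents that add atoms: dioxygen, O=O
Why: Et3B and oxygen start a tin-radical chain: Bu3Sn• takes bromine from 17 and the primary acetal radical adds to C4 of the ring alkene. The closest known reaction type is the Ueno–Stork haloacetal cyclisation run under air so that the cyclised radical is hydroxylated. One ring closes, the oxolane, by 5-exo-trig attack. C4 is set by the tether: a five-membered ring fused from the C5 oxygen can only be cis, so the new C4–C bond is cis to C5–O. C3 is set by the bicyclic shape: oxygen meets the secondary C3 radical on the convex face, away from the new ring and the axial vinyl group, giving C3–O trans to C4–C; the peroxyl radical takes hydrogen from Bu3SnH to give 18, which PPh3 reduces to 19. The step needs 5-exo closure onto C4 to beat both 6-exo attack on the C6 propenyl group and direct oxygen capture of the primary radical; the cis allylic geometry makes the closure fast, and a low oxygen level (air, slow tin addition) holds back early capture. The acetal carbon is not controlled and is removed later.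

Step 12
Reactants: 20 ethyl 2-[bis(2,2,2-trifluoroethoxy)phosphoryl]propanoate
Product: 21 2-[bis(2,2,2-trifluoroethoxy)phosphoryl]propanoic acid
Conditions: Me3SnOH, ClCH2CH2Cl, 80 °C; then 1 M HCl wash
Reagents that add atoms: trimethyltin hydroxide, C[Sn](C)(C)O
Why: Tin-hydroxide ester cleavage under near-neutral conditions; the carboxylic ester is cleaved while the base-sensitive trifluoroethyl phosphonate esters are left alone.

Step 13
Reactants: 19 cis-fused lactol ethyl acetal with free C3 hydroxyl; 21 2-[bis(2,2,2-trifluoroethoxy)phosphoryl]propanoic acid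
Product: 22 C3 ester of 19 with 21 (phosphonopropanoate)
Conditions: DCC, DMAP (cat.), CH2Cl2, 0 °C → rt
Reagents that add atoms: none
Why: Steglich esterification; C3–OH is the only free hydroxyl (C5–O is in the acetal, the primary oxygen is silylated), and α-phosphono acids acylate hindered secondary alcohols readily.

Step 14
Reactants: 23 (2Z)-but-2-ene-1,4-diyl diacetate
Product: 24 2-oxoethyl acetate
Conditions: O3, CH2Cl2, −78 °C; then Me2S, −78 °C → rt
Reagents that add atoms: ozone, [O-][O+]=O
Why: Ozonolysis with reductive work-up; the symmetrical alkene gives two equivalents of the aldehyde, which is used fresh.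

Step 15
Reactants: 22 phosphonopropanoate of 19; 24 2-oxoethyl acetate
Product: 26 C3 (2Z)-4-acetoxy-2-methylbut-2-enoate of 19, via potassium phosphonate carbanion 25 (not isolated)
Conditions: KN(SiMe3)2, 18-crown-6, THF, −78 °C; then 24, −78 °C
Reagents that add atoms: none
Why: Still–Gennari variant of the Horner–Wadsworth–Emmons olefination; the electron-poor phosphonate with a dissociated potassium counter-ion eliminates from the kinetic adduct, which places the ester cis to the CH2OAc group (Z). The acetate arrives in place, so no free Z-configured γ-hydroxy ester or acid is ever formed.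

Step 16
Reactants: 26 C3 (2Z)-4-acetoxy-2-methylbut-2-enoate of 19
Product: 27 6-ethenyl-2-hydroxy-7-(3-hydroxyprop-1-en-2-yl)-6-methyloctahydro-1-benzofuran-4-yl (2Z)-4-acetoxy-2-methylbut-2-enoate (lactol)
Conditions: 1 M HCl (aq), THF, 0 °C → rt
Reagents that add atoms: water, O
Why: Acid hydrolysis of the 2-alkoxyoxolane acetal and of the primary silyl ether in one operation; the conjugated ester and the primary acetate hydrolyse much more slowly under dilute acid.

Step 17
Reactants: 27 lactol with free primary alcohol
Product: 28 3-methylidene analogue of 27 (α-methylene lactol)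
Conditions: CH2O (37% aq.), pyrrolidine (20 mol%), EtCO2H (20 mol%), i-PrOH, 45 °C
Reagents that add atoms: formaldehyde, C=O
Why: Amine-catalysed Mannich condensation (α-methylenation of an aldehyde); the enamine of the open hydroxy-aldehyde adds to the formaldehyde-derived iminium ion and loses the amine. C4 is not enolised through to the ring, so its configuration is kept.

Step 18
Reactants: 28 α-methylene lactol
Product: 29 2-[(1S,2S,3R,4R,6S)-6-{[(2Z)-4-acetoxy-2-methylbut-2-enoyl]oxy}-4-ethenyl-2-hydroxy-3-(3-hydroxyprop-1-en-2-yl)-4-methylcyclohexyl]prop-2-enoic acid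
Conditions: NaClO2, NaH2PO4, 2-methyl-2-butene, t-BuOH/H2O, 0 °C
Reagents that add atoms: sodium chlorite, [Na+].[O-]Cl=O
Why: Pinnick oxidation of the open enal form of the lactol gives the acrylic acid and frees the C5 hydroxyl in the same event; the primary allylic alcohol is not touched by chlorite. The phosphate buffer and an extraction near pH 4–5 avoid the strong acid that would close the cis γ-lactone.

## Compound list

1 | methyl (2E,4E)-hexa-2,4-dienoate | COC(=O)/C=C/C=C/C | starting material
2 | lithium 1-methoxyhexa-1,3,5-trien-1-olate | [Li+].[O-]C(OC)=CC=CC=C | intermediate (not isolated)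
3 | methyl (3E)-hexa-3,5-dienoate | COC(=O)C/C=C/C=C | intermediate
4 | 2-methylprop-2-enal | CC(=C)C=O | starting material
5 | methyl 2-[(1R,6S)-6-formyl-6-methylcyclohex-2-en-1-yl]acetate (formyl cis to the ester arm) | O=C[C@@]1(C)CCC=C[C@H]1CC(=O)OC | intermediate
6 | (1S,2R)-2-(2-methoxy-2-oxoethyl)-1-methylcyclohex-3-ene-1-carboxylic acid | OC(=O)[C@@]1(C)CCC=C[C@H]1CC(=O)OC | intermediate
7 | methyl 2-(4-iodo-1-methyl-7-oxo-6-oxabicyclo[3.2.1]octan-8-yl)acetate; lactone from the C1 carboxyl to the C5 oxygen, iodine on C4 trans to that oxygen, ester arm on C6 cis to the lactone bridge | O=C2[C@@]1(C)CC[C@H](I)[C@@H](O2)[C@H]1CC(=O)OC | intermediate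
8 | methyl 2-(1-methyl-7-oxo-6-oxabicyclo[3.2.1]oct-3-en-8-yl)acetate; configuration at C1, C5, C6 as in 7 | O=C2[C@@]1(C)CC=C[C@@H](O2)[C@H]1CC(=O)OC | intermediate
9 | lithium enolate of the ester arm of 8 | O=C2[C@@]1(C)CC=C[C@@H](O2)[C@H]1C=C([O-])OC.[Li+] | intermediate (not isolated)
10 | methyl 3-(dimethylamino)-2-(1-methyl-7-oxo-6-oxabicyclo[3.2.1]oct-3-en-8-yl)propanoate | O=C2[C@@]1(C)CC=C[C@@H](O2)[C@H]1C(CN(C)C)C(=O)OC | intermediate (not isolated)
11 | N-methyl quaternary ammonium iodide of 10 | O=C2[C@@]1(C)CC=C[C@@H](O2)[C@H]1C(C[N+](C)(C)C)C(=O)OC.[I-] | intermediate (not isolated)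
12 | methyl 2-(1-methyl-7-oxo-6-oxabicyclo[3.2.1]oct-3-en-8-yl)prop-2-enoate | O=C2[C@@]1(C)CC=C[C@@H](O2)[C@H]1C(=C)C(=O)OC | intermediate
13 | 8-(3-hydroxyprop-1-en-2-yl)-1-methyl-6-oxabicyclo[3.2.1]oct-3-en-7-ol (both anomers) | OC2[C@@]1(C)CC=C[C@@H](O2)[C@H]1C(=C)CO | intermediate
14 | (1R,5R,6R)-5-ethenyl-6-(3-hydroxyprop-1-en-2-yl)-5-methylcyclohex-2-en-1-ol (hydroxyl, vinyl and C6 arm all cis) | C=C[C@@]1(C)CC=C[C@@H](O)[C@H]1C(=C)CO | intermediate
15 | (1R,5R,6R)-6-[3-(tert-butyldimethylsilyloxy)prop-1-en-2-yl]-5-ethenyl-5-methylcyclohex-2-en-1-ol | C=C[C@@]1(C)CC=C[C@@H](O)[C@H]1C(=C)CO[Si](C)(C)C(C)(C)C | intermediate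
16 | ethyl vinyl ether | C=COCC | starting material
17 | 2-bromo-1-ethoxyethyl acetal of 15 at the ring oxygen (both acetal epimers; ring configuration as in 15) | C=C[C@@]1(C)CC=C[C@@H](OC(CBr)OCC)[C@H]1C(=C)CO[Si](C)(C)C(C)(C)C | intermediate (key-step precursor)
18 | C3 hydroperoxide of 19 | C=C[C@@]1(C)C[C@H](OO)[C@H]2CC(OCC)O[C@H]2[C@H]1C(=C)CO[Si](C)(C)C(C)(C)C | intermediate (not isolated)
19 | 2-ethoxy-6-ethenyl-6-methyl-7-[3-(tert-butyldimethylsilyloxy)prop-1-en-2-yl]octahydro-1-benzofuran-4-ol; cis ring fusion, C3 hydroxyl trans to the C4–CH2 bond, vinyl and C6 arm cis to the C5 oxygen, both acetal epimers | C=C[C@@]1(C)C[C@H](O)[C@H]2CC(OCC)O[C@H]2[C@H]1C(=C)CO[Si](C)(C)C(C)(C)C | intermediate (key-step product)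
20 | ethyl 2-[bis(2,2,2-trifluoroethoxy)phosphoryl]propanoate | CCOC(=O)C(C)P(=O)(OCC(F)(F)F)OCC(F)(F)F | starting material
21 | 2-[bis(2,2,2-trifluoroethoxy)phosphoryl]propanoic acid | OC(=O)C(C)P(=O)(OCC(F)(F)F)OCC(F)(F)F | intermediate
22 | ester of the C3 hydroxyl of 19 with 21 | C=C[C@@]1(C)C[C@H](OC(=O)C(C)P(=O)(OCC(F)(F)F)OCC(F)(F)F)[C@H]2CC(OCC)O[C@H]2[C@H]1C(=C)CO[Si](C)(C)C(C)(C)C | intermediate
23 | (2Z)-but-2-ene-1,4-diyl diacetate | CC(=O)OC/C=C\COC(C)=O | starting material
24 | 2-oxoethyl acetate | CC(=O)OCC=O | intermediate
25 | potassium salt of the phosphonate carbanion of 22 | C=C[C@@]1(C)C[C@H](OC(=O)[C-](C)P(=O)(OCC(F)(F)F)OCC(F)(F)F)[C@H]2CC(OCC)O[C@H]2[C@H]1C(=C)CO[Si](C)(C)C(C)(C)C.[K+] | intermediate (not isolated)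
26 | (2Z)-4-acetoxy-2-methylbut-2-enoate of 19 at C3 | C=C[C@@]1(C)C[C@H](OC(=O)/C(C)=C\COC(C)=O)[C@H]2CC(OCC)O[C@H]2[C@H]1C(=C)CO[Si](C)(C)C(C)(C)C | intermediate
27 | 6-ethenyl-2-hydroxy-7-(3-hydroxyprop-1-en-2-yl)-6-methyloctahydro-1-benzofuran-4-yl (2Z)-4-acetoxy-2-methylbut-2-enoate (ring configuration as in 19) | C=C[C@@]1(C)C[C@H](OC(=O)/C(C)=C\COC(C)=O)[C@H]2CC(O)O[C@H]2[C@H]1C(=C)CO | intermediate
28 | 3-methylidene analogue of 27 | C=C[C@@]1(C)C[C@H](OC(=O)/C(C)=C\COC(C)=O)[C@H]2C(=C)C(O)O[C@H]2[C@H]1C(=C)CO | intermediate
29 | 2-[(1S,2S,3R,4R,6S)-6-{[(2Z)-4-acetoxy-2-methylbut-2-enoyl]oxy}-4-ethenyl-2-hydroxy-3-(3-hydroxyprop-1-en-2-yl)-4-methylcyclohexyl]prop-2-enoic acid | C=C[C@@]1(C)C[C@H](OC(=O)/C(C)=C\COC(C)=O)[C@@H](C(=C)C(=O)O)[C@@H](O)[C@H]1C(=C)CO | target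

## Step count and least certain steps

Total: 18 steps. Longest linear sequence: 16 steps (1–11, 13, 15–18); steps 12 and 14 prepare the two side-chain reagents.

Step 11 (key step). The most likely failure is loss of the radical chain to the wrong partner. Oxygen can capture the primary radical before it closes, because ring closure and oxygen capture run at similar rates in air-saturated solvent. Tin hydride can also reduce the C3 radical before oxygen arrives. The fallback separates the two events. It sets out from 15: N-iodosuccinimide and 16 give the iodoacetal F1, and Et3B-initiated iodine-atom transfer in degassed solvent closes the ring to the C3 iodide F2 with no oxygen present. F2 is then treated with Bu3SnH under dry air. The C3 radical is now formed directly and meets oxygen on the convex face, giving 18, which PPh3 reduces. The fallback comes back to the route at 19.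

Step 2. The most likely failure is poor endo or facial selectivity, since the α-methyl group of 4 weakens the endo preference and the ester of 3 can compete for the boron centre; slow reconjugation of 3 under acid is a second risk. The fallback sets out from 3 and 4. Me2AlCl-promoted cycloaddition gives 5 together with its mirror image F3, and chlorite oxidation gives 6 together with its mirror image F4. Crystallisation with the appropriate enantiomer of 1-phenylethylamine gives the 1-phenylethylammonium salt F5 of the wanted acid, and acidification returns to the route at 6.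

Step 15. The most likely failure is erosion of Z selectivity on the hindered secondary ester, with base-induced self-condensation of 24 as a side reaction. The fallback moves the olefination off the substrate. It sets out from 21: DCC and 2-(trimethylsilyl)ethanol give the 2-(trimethylsilyl)ethyl phosphonate F6, and olefination with 24 gives 2-(trimethylsilyl)ethyl (2Z)-4-acetoxy-2-methylbut-2-enoate F7, whose isomers are separated at this small-molecule stage. CF3CO2H then frees (2Z)-4-acetoxy-2-methylbut-2-enoic acid F8. Yamaguchi esterification of 19 with F8 (2,4,6-trichlorobenzoyl chloride, Et3N, toluene, no DMAP) comes back to the route at 26.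

Step 17. The most likely failure is slow enamine formation, because 27 is largely closed as the lactol, while the amine can add reversibly to the unsaturated esters. The fallback exposes the aldehyde in open-chain form. It sets out from 26: propane-1,3-dithiol and BF3·OEt2 open the acetal to the dithiane alcohol F9, and Et3SiOTf with 2,6-lutidine gives the C5 triethylsilyl ether F10. MeI and NaHCO3 in aqueous MeCN release the free aldehyde F11, which dimethylmethyleneammonium iodide and Et3N convert into the enal F12. HF·pyridine removes both silyl groups and the hydroxy enal closes, coming back to the route at 28.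

## Further compounds

F1 | step 11 | 2-iodo-1-ethoxyethyl acetal of 15 | C=C[C@@]1(C)CC=C[C@@H](OC(CI)OCC)[C@H]1C(=C)CO[Si](C)(C)C(C)(C)C
F2 | step 11 | C3 iodide analogue of 19 (iodine in place of hydroxyl, C3 epimers) | C=C[C@@]1(C)CC(I)[C@H]2CC(OCC)O[C@H]2[C@H]1C(=C)CO[Si](C)(C)C(C)(C)C
F3 | step 2 | methyl 2-[(1S,6R)-6-formyl-6-methylcyclohex-2-en-1-yl]acetate (mirror image of 5) | O=C[C@]1(C)CCC=C[C@@H]1CC(=O)OC
F4 | step 2 | (1R,2S)-2-(2-methoxy-2-oxoethyl)-1-methylcyclohex-3-ene-1-carboxylic acid (mirror image of 6) | OC(=O)[C@]1(C)CCC=C[C@@H]1CC(=O)OC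
F5 | step 2 | 1-phenylethylammonium salt of 6 (amine stereochemistry not shown) | CC([NH3+])c1ccccc1.[O-]C(=O)[C@@]1(C)CCC=C[C@H]1CC(=O)OC
F6 | step 15 | 2-(trimethylsilyl)ethyl 2-[bis(2,2,2-trifluoroethoxy)phosphoryl]propanoate | C[Si](C)(C)CCOC(=O)C(C)P(=O)(OCC(F)(F)F)OCC(F)(F)F
F7 | step 15 | 2-(trimethylsilyl)ethyl (2Z)-4-acetoxy-2-methylbut-2-enoate | C[Si](C)(C)CCOC(=O)/C(C)=C\COC(C)=O
F8 | step 15 | (2Z)-4-acetoxy-2-methylbut-2-enoic acid | OC(=O)/C(C)=C\COC(C)=O
F9 | step 17 | open-chain 1,3-dithiane with free C5 hydroxyl derived from 26 | C=C[C@@]1(C)C[C@H](OC(=O)/C(C)=C\COC(C)=O)[C@@H](CC2SCCCS2)[C@@H](O)[C@H]1C(=C)CO[Si](C)(C)C(C)(C)C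
F10 | step 17 | C5 triethylsilyl ether of F9 | C=C[C@@]1(C)C[C@H](OC(=O)/C(C)=C\COC(C)=O)[C@@H](CC2SCCCS2)[C@@H](O[Si](CC)(CC)CC)[C@H]1C(=C)CO[Si](C)(C)C(C)(C)C
F11 | step 17 | open-chain aldehyde from F10 | C=C[C@@]1(C)C[C@H](OC(=O)/C(C)=C\COC(C)=O)[C@@H](CC=O)[C@@H](O[Si](CC)(CC)CC)[C@H]1C(=C)CO[Si](C)(C)C(C)(C)C
F12 | step 17 | open-chain α-methylene aldehyde from F11 | C=C[C@@]1(C)C[C@H](OC(=O)/C(C)=C\COC(C)=O)[C@@H](C(=C)C=O)[C@@H](O[Si](CC)(CC)CC)[C@H]1C(=C)CO[Si](C)(C)C(C)(C)C
A1 | alternative 1 | tert-butyl 2-[6-(tert-butyldimethylsilyloxy)-4-methyl-2-oxocyclohex-3-en-1-yl]acetate (substituents trans) | CC1C[C@H](O[Si](C)(C)C(C)(C)C)[C@@H](CC(=O)OC(C)(C)C)C(=O)C=1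
A2 | alternative 1 | 1-methoxy-4-[(prop-2-yn-1-yloxy)methyl]benzene | C#CCOCc1ccc(OC)cc1
A3 | alternative 1 | cis-fused bicyclo[4.2.0]oct-7-en-2-one photoadduct | C2[C@@]1(C)C[C@H](O[Si](C)(C)C(C)(C)C)[C@@H](CC(=O)OC(C)(C)C)C(=O)[C@H]1C=2COCc3ccc(OC)cc3
A4 | alternative 2 | tert-butyl{[(6E)-2-methoxy-6-methyl-8-(trimethylsilyl)octa-1,6-dien-4-yl]oxy}dimethylsilane | C=C(OC)C[C@@H](O[Si](C)(C)C(C)(C)C)C/C(C)=C/C[Si](C)(C)C
A5 | alternative 2 | 3-methyl-3-vinyl-5-silyloxycyclohexanone dimethyl ketal (vinyl cis to oxygen) | C=C[C@@]1(C)CC(OC)(OC)C[C@@H](O[Si](C)(C)C(C)(C)C)C1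
A6 | alternative 3 | acyclic aldehyde carrying the 2-(bromomethyl)alkenoate | C=C[C@@](C)(C[C@H](OCc1ccc(OC)cc1)C=C(CBr)C(=O)OCC[Si](C)(C)C)[C@@H](C=O)C(=C)CO[Si](C)(C)C(C)(C)C
A7 | alternative 3 | fully substituted cyclohexanol with α-methylene ester | C=C[C@@]1(C)C[C@H](OCc2ccc(OC)cc2)[C@@H](C(=C)C(=O)OCC[Si](C)(C)C)[C@@H](O)[C@H]1C(=C)CO[Si](C)(C)C(C)(C)C
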